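**Retrosynthetic overview**

1. Ring atoms are numbered as in the name of the target: C1 carries the pentenol chain, C2 is CMe2, C3 and C5 are CHBr, C4 is CH2, C6 is C=CH2. The C5 bromide is made last from an allylic alcohol (substitution with inversion), the alcohol from a 6-methylidene 5-ketone, and the methylidene carbon by aminomethylation of a regiodefined C5 silyl enol ether.
2. One of the two C2 methyl groups is carried as a formyl group and reduced (tosylhydrazone) once the ring exists.
3. Key disconnection: the only ring is formed in one enantioselective Diels–Alder reaction that makes the C1–C2 and C3–C4 bonds. The diene is a 2-silyloxy-1,3-diene (C4, C5, C6, C1 and the whole side chain); the dienophile is (E)-3-bromo-2-methylprop-2-enal (C3, C2, one methyl, the formyl carbon), so the secondary C3 bromide arrives with the dienophile.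
4. Enabling feature: C3 (CHBr) is beta to the quaternary C2, so with one C2 methyl at the aldehyde level the C2–C3 unit is a beta-bromo enal. The C5(Br)/C6(=CH2) pair is the retron of an enol ether on C5. Oxygen on C5 and the alkyl chain on C1 sit 1,3 on the diene and both direct C4 onto C3.
5. The diene comes in three steps from (S)-linalool (chiral pool: its C1–C6 and carbinol centre become the side chain and ring C1); the dienophile comes from methacrolein.

Key step: step 5

Remark: (S)-(+)-linalool is taken as the commercial, enantiomerically enriched starting material; the facial sense of the (S)-configured oxazaborolidinium catalyst in step 5 is assigned by analogy with its cycloadditions of 2-methylacrolein, and its mirror-image form would be used should the sense prove opposite.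

**Route**

Step 1
Reactants: 1 (S)-linalool [(3S)-3,7-dimethylocta-1,6-dien-3-ol]
Product: 2 triethyl{[(3S)-3,7-dimethylocta-1,6-dien-3-yl]oxy}silane
Conditions: Et3SiOTf, 2,6-lutidine, CH2Cl2, −78 → 0 °C
Reagents that add atoms: triethylsilyl trifluoromethanesulfonate, CC[Si](CC)(CC)OS(=O)(=O)C(F)(F)F
Why: Silylation of a tertiary allylic alcohol with a silyl triflate and a hindered pyridine base is routine and leaves the carbinol stereocentre untouched (silyl ether protection).

Step 2
Reactants: 2 triethylsilyl ether of (S)-linalool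
Product: 4 (3E,7S)-7-methyl-7-[(triethylsilyl)oxy]nona-3,8-dien-2-one, via aldehyde 3 (not isolated)
Conditions: O3, CH2Cl2, pyridine, Sudan Red 7B, −78 °C; PPh3, −78 °C → rt; then Ph3P=CHC(O)CH3, rt
Reagents that add atoms: 1-(triphenyl-λ5-phosphanylidene)propan-2-one, CC(=O)C=P(c1ccccc1)(c1ccccc1)c1ccccc1; ozone, [O-][O+]=O (supplies the carbonyl oxygen of 3 only)
Why: The electron-rich trisubstituted alkene should be ozonised well before the monosubstituted vinyl group (end point shown by the dye), and the stabilised ylide then gives the (E)-enone (chemoselective ozonolysis followed by Wittig reaction).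

Step 3
Reactants: 4 (3E,7S)-enone
Product: 5 (3E,7S)-7-methyl-7-[(triethylsilyl)oxy]-2-{[tri(propan-2-yl)silyl]oxy}nona-1,3,8-triene
Conditions: iPr3SiOTf, Et3N, Et2O, 0 °C → rt
Reagents that add atoms: tri(propan-2-yl)silyl trifluoromethanesulfonate, CC(C)[Si](C(C)C)(C(C)C)OS(=O)(=O)C(F)(F)F
Why: Soft enolisation of a methyl enone with a silyl triflate and Et3N removes a proton of the methyl group and should give the cross-conjugated 2-silyloxy-1,3-diene with the (E)-alkene intact (silyl dienol ether formation).

Step 4
Reactants: 6 methacrolein (2-methylprop-2-enal)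
Product: 8 (2E)-3-bromo-2-methylprop-2-enal, via 2,3-dibromo-2-methylpropanal 7 (not isolated)
Conditions: Br2, CH2Cl2, −78 → 0 °C; then Et3N, 0 °C → rt
Reagents that add atoms: bromine, BrBr
Why: Bromine adds across the alkene and Et3N removes HBr from the non-enolisable dibromide to give the conjugated beta-bromo enal, expected as the (E)-isomer with bromine anti to the formyl group (bromination–dehydrobromination).

Step 5
Reactants: 5 2-silyloxy diene; 8 (2E)-3-bromo-2-methylprop-2-enal
Product: 9 (1S,2R,6R)-6-bromo-1-methyl-2-{(3S)-3-methyl-3-[(triethylsilyl)oxy]pent-4-en-1-yl}-4-{[tri(propan-2-yl)silyl]oxy}cyclohex-3-ene-1-carbaldehyde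
Conditions: (S)-3,3-diphenyl-1-(2-methylphenyl)tetrahydro-1H,3H-pyrrolo[1,2-c][1,3,2]oxazaborole·HNTf2 (20 mol %), CH2Cl2, −78 °C
Reagents that add atoms: none
Why: Concerted but asynchronous normal-demand [4+2] cycloaddition (Diels–Alder reaction) with the formyl oxygen of 8 bound to the cationic boron of the catalyst; the closest precedent is the oxazaborolidinium-catalysed enantioselective Diels–Alder reaction of 2-silyloxy-1,3-dienes with alpha-substituted acroleins. The six-membered carbocycle is closed by the cycloaddition itself, suprafacially on both partners, the bond from the unsubstituted diene terminus to the bromine-bearing beta-carbon running ahead of the bond that creates the quaternary carbon. The 2-silyloxy group and the 4-alkyl group of 5 both enlarge the HOMO coefficient at the unsubstituted terminus, which therefore joins the beta-carbon of 8, so that the formyl-bearing carbon ends up next to the side-chain carbon. The (E)-geometry of the diene and an endo orientation of the boron-bound formyl group place the side chain cis to the formyl group, and the (E)-geometry of 8 (bromine trans to formyl) then places bromine trans to the side chain, as the target requires. The absolute configuration is set by the catalyst, which shields one face of the s-trans enal; the remote (S)-carbinol centre has no influence and the isolated vinyl group does not compete as diene or dienophile. The step needs regio-, endo- and enantioface-selectivity, secured respectively by the matched 1,3-donor pattern of the diene, the Lewis-acid-bound formyl group and the chiral catalyst.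

Step 6
Reactants: 9 cycloadduct aldehyde
Product: 10 N'-[(E)-{(1S,2R,6R)-6-bromo-1-methyl-2-{(3S)-3-methyl-3-[(triethylsilyl)oxy]pent-4-en-1-yl}-4-{[tri(propan-2-yl)silyl]oxy}cyclohex-3-en-1-yl}methylidene]-4-methylbenzenesulfonohydrazide
Conditions: TsNHNH2, MgSO4, THF, rt
Reagents that add atoms: 4-methylbenzenesulfonohydrazide, Cc1ccc(cc1)S(=O)(=O)NN
Why: Condensation of the non-enolisable aldehyde with tosylhydrazide should proceed under neutral conditions that leave the silyl enol ether intact (tosylhydrazone formation).

Step 7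
Reactants: 10 tosylhydrazone
Product: 13 {[(3R,5R)-5-bromo-4,4-dimethyl-3-{(3S)-3-methyl-3-[(triethylsilyl)oxy]pent-4-en-1-yl}cyclohex-1-en-1-yl]oxy}tri(propan-2-yl)silane, via tosylhydrazine 11 (not isolated), via monoalkyldiazene 12 (not isolated)
Conditions: catecholborane, CHCl3, 0 °C; then NaOAc·3H2O, 50 °C
Reagents that add atoms: none
Why: Catecholborane adds hydride to the C=N bond and acetate then releases sulfinate to give a monoalkyldiazene that loses N2, so the formyl carbon becomes the second methyl group without touching the bromide or the enol ether (borane variant of the Caglioti tosylhydrazone reduction).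

Step 8
Reactants: 13 silyl enol ether
Product: 16 (3R,5R)-5-bromo-4,4-dimethyl-2-methylidene-3-{(3S)-3-methyl-3-[(triethylsilyl)oxy]pent-4-en-1-yl}cyclohexan-1-one, via Mannich base 14 (not isolated), via amine N-oxide 15 (not isolated)
Conditions: [Me2N=CH2]+ I−, CH2Cl2, rt; aq. NaHCO3 wash; crude amine, mCPBA, CH2Cl2, 0 °C → rt
Reagents that add atoms: N,N-dimethylmethaniminium iodide, C=[N+](C)C.[I-]; 3-chloroperoxybenzoic acid, OOC(=O)c1cccc(Cl)c1 (supplies the oxygen of 15 only)
Why: The regiodefined silyl enol ether is aminomethylated by the preformed iminium salt only at the ring carbon next to the side-chain carbon, and the N-oxide of the Mannich base undergoes syn elimination at room temperature, so the methylidene group is unveiled without base and the beta-bromo ketone is not enolised (Mannich reaction of a silyl enol ether, then Cope elimination).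

Step 9
Reactants: 16 alpha-methylidene ketone
Product: 17 (1S,3R,5R)-5-bromo-4,4-dimethyl-2-methylidene-3-{(3S)-3-methyl-3-[(triethylsilyl)oxy]pent-4-en-1-yl}cyclohexan-1-ol
Conditions: (R)-1-methyl-3,3-diphenyltetrahydro-1H,3H-pyrrolo[1,2-c][1,3,2]oxazaborole (20 mol %), catecholborane, toluene, −78 °C; MeOH quench
Reagents that add atoms: none
Why: With the methylidene-bearing carbon as the large group, the (R)-oxazaborolidine should direct 1,2-hydride delivery to give the (1S)-allylic alcohol with hydroxyl trans to the side chain, the new stereocentre being set by the catalyst (Corey–Bakshi–Shibata reduction).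

Step 10
Reactants: 17 allylic alcohol
Product: 18 triethyl({(3S)-5-[(1S,3R,5R)-3,5-dibromo-2,2-dimethyl-6-methylidenecyclohexyl]-3-methylpent-1-en-3-yl}oxy)silane
Conditions: CBr4, PPh3, CH2Cl2, −20 → 0 °C
Reagents that add atoms: tetrabromomethane, BrC(Br)(Br)Br
Why: Displacement of the oxyphosphonium group by bromide with inversion at the secondary allylic carbon should place bromine cis to the side chain and trans to the other bromine (Appel reaction).

Step 11
Reactants: 18 triethylsilyl ether of the target
Product: 19 (3S)-5-[(1S,3R,5R)-3,5-dibromo-2,2-dimethyl-6-methylidenecyclohexyl]-3-methylpent-1-en-3-ol (target)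
Conditions: HF·pyridine, pyridine, THF, 0 °C
Reagents that add atoms: none
Why: Buffered HF·pyridine should cleave the tertiary triethylsilyl ether without ionising the tertiary allylic alcohol or the allylic bromide (fluoride-mediated desilylation).

**Compound list**

1 | (3S)-3,7-dimethylocta-1,6-dien-3-ol, (S)-linalool | C=C[C@@](C)(O)CCC=C(C)C | starting material
2 | triethyl{[(3S)-3,7-dimethylocta-1,6-dien-3-yl]oxy}silane | C=C[C@@](C)(O[Si](CC)(CC)CC)CCC=C(C)C | intermediate
3 | (4S)-4-methyl-4-[(triethylsilyl)oxy]hex-5-enal | C=C[C@@](C)(O[Si](CC)(CC)CC)CCC=O | intermediate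
4 | (3E,7S)-7-methyl-7-[(triethylsilyl)oxy]nona-3,8-dien-2-one | C=C[C@@](C)(O[Si](CC)(CC)CC)CC/C=C/C(C)=O | intermediate
5 | (3E,7S)-7-methyl-7-[(triethylsilyl)oxy]-2-{[tri(propan-2-yl)silyl]oxy}nona-1,3,8-triene | C=C[C@@](C)(O[Si](CC)(CC)CC)CC/C=C/C(=C)O[Si](C(C)C)(C(C)C)C(C)C | intermediate
6 | 2-methylprop-2-enal (methacrolein) | CC(=C)C=O | starting material
7 | 2,3-dibromo-2-methylpropanal (racemic) | CC(Br)(CBr)C=O | intermediate
8 | (2E)-3-bromo-2-methylprop-2-enal | O=C/C(C)=C/Br | intermediate
9 | (1S,2R,6R)-6-bromo-1-methyl-2-{(3S)-3-methyl-3-[(triethylsilyl)oxy]pent-4-en-1-yl}-4-{[tri(propan-2-yl)silyl]oxy}cyclohex-3-ene-1-carbaldehyde (side chain and formyl cis, bromine trans to both) | C=C[C@@](C)(O[Si](CC)(CC)CC)CC[C@@H]1C=C(O[Si](C(C)C)(C(C)C)C(C)C)C[C@@H](Br)[C@]1(C)C=O | intermediate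
10 | (E)-tosylhydrazone of 9 | C=C[C@@](C)(O[Si](CC)(CC)CC)CC[C@@H]1C=C(O[Si](C(C)C)(C(C)C)C(C)C)C[C@@H](Br)[C@]1(C)/C=N/NS(=O)(=O)c2ccc(C)cc2 | intermediate
11 | N'-{[(1S,2R,6R)-cyclohexenyl]methyl}-4-methylbenzenesulfonohydrazide from hydride addition to 10 (present as its N-boryl derivative) | C=C[C@@](C)(O[Si](CC)(CC)CC)CC[C@@H]1C=C(O[Si](C(C)C)(C(C)C)C(C)C)C[C@@H](Br)[C@]1(C)CNNS(=O)(=O)c2ccc(C)cc2 | intermediate
12 | {[(1S,2R,6R)-cyclohexenyl]methyl}diazene formed from 11 by loss of sulfinate | C=C[C@@](C)(O[Si](CC)(CC)CC)CC[C@@H]1C=C(O[Si](C(C)C)(C(C)C)C(C)C)C[C@@H](Br)[C@]1(C)CN=N | intermediate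
13 | {[(3R,5R)-5-bromo-4,4-dimethyl-3-{(3S)-3-methyl-3-[(triethylsilyl)oxy]pent-4-en-1-yl}cyclohex-1-en-1-yl]oxy}tri(propan-2-yl)silane | C=C[C@@](C)(O[Si](CC)(CC)CC)CC[C@@H]1C=C(O[Si](C(C)C)(C(C)C)C(C)C)C[C@@H](Br)C1(C)C | intermediate
14 | (3R,5R)-5-bromo-2-[(dimethylamino)methyl]-4,4-dimethyl-3-{(3S)-3-methyl-3-[(triethylsilyl)oxy]pent-4-en-1-yl}cyclohexan-1-one (both C2 epimers) | C=C[C@@](C)(O[Si](CC)(CC)CC)CC[C@@H]1C(CN(C)C)C(=O)C[C@@H](Br)C1(C)C | intermediate
15 | N-oxide of 14 | C=C[C@@](C)(O[Si](CC)(CC)CC)CC[C@@H]1C(C[N+](C)(C)[O-])C(=O)C[C@@H](Br)C1(C)C | intermediate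
16 | (3R,5R)-5-bromo-4,4-dimethyl-2-methylidene-3-{(3S)-3-methyl-3-[(triethylsilyl)oxy]pent-4-en-1-yl}cyclohexan-1-one | C=C[C@@](C)(O[Si](CC)(CC)CC)CC[C@@H]1C(=C)C(=O)C[C@@H](Br)C1(C)C | intermediate
17 | (1S,3R,5R)-5-bromo-4,4-dimethyl-2-methylidene-3-{(3S)-3-methyl-3-[(triethylsilyl)oxy]pent-4-en-1-yl}cyclohexan-1-ol (hydroxyl trans to side chain, cis to bromine) | C=C[C@@](C)(O[Si](CC)(CC)CC)CC[C@@H]1C(=C)[C@@H](O)C[C@@H](Br)C1(C)C | intermediate
18 | triethyl({(3S)-5-[(1S,3R,5R)-3,5-dibromo-2,2-dimethyl-6-methylidenecyclohexyl]-3-methylpent-1-en-3-yl}oxy)silane | C=C[C@@](C)(O[Si](CC)(CC)CC)CC[C@@H]1C(=C)[C@H](Br)C[C@@H](Br)C1(C)C | intermediate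
19 | (3S)-5-[(1S,3R,5R)-3,5-dibromo-2,2-dimethyl-6-methylidenecyclohexyl]-3-methylpent-1-en-3-ol | C=C[C@@](C)(O)CC[C@@H]1C(=C)[C@H](Br)C[C@@H](Br)C1(C)C | target

**Step count and risks**

Total: 11 steps. Longest linear sequence: 10 steps (steps 1–3 and 5–11, from (S)-linalool).

Steps most likely to fail:

Step 5 (key cycloaddition). Under Lewis acid activation the reaction may turn stepwise: conjugate addition of the enol ether terminus, then loss of bromide from the resulting enolate instead of ring closure. Facial discrimination of the trisubstituted enal may also be incomplete. Fallback, setting out again from 5 and 8: the cycloaddition is run without any Lewis acid (toluene, BHT, 80 °C, sealed tube), where the concerted pathway has no enolate intermediate. The same regio- and endo-preference should then give 9 together with its ring-diastereomer, the (1R,2S,6S)-configured aldehyde F1. Stereocontrol is thereby moved from the catalyst to a separation (preparative HPLC on a chiral phase, or crystallisation after step 6), and the route is rejoined at 9.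

Step 8 (methylidene introduction). The beta-bromo ketone may lose HBr by enolisation towards the ring CH2, promoted by the basic Mannich amine, and the alpha-methylidene ketone may dimerise. Fallback, setting out from 13: alkylation of the silyl enol ether with chloromethyl phenyl sulfide and ZnBr2 (CH2Cl2, rt) should give the 2-[(phenylsulfanyl)methyl] ketone F2. Oxidation with NaIO4 (MeOH, H2O, 0 °C) gives the sulfoxide F3, whose thermal syn elimination (toluene, CaCO3, 80 °C) unveils the methylidene group under neutral conditions. The route is rejoined at 16.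

Step 10 (allylic bromide). Bromide may attack the methylidene terminus (allylic transposition to the primary bromide), or the oxyphosphonium intermediate may ionise with loss of configuration. Fallback, setting out from 17: activation and displacement are separated. The allylic methanesulfonate F4 is formed at low temperature (Ms2O, 2,6-lutidine, CH2Cl2, −40 °C) and displaced directly by a soluble bromide (Bu4NBr, acetone, −20 °C) with inversion. The route is rejoined at 18.

Further compounds
F1 | step 5 | (1R,2S,6S)-6-bromo-1-methyl-2-{(3S)-3-methyl-3-[(triethylsilyl)oxy]pent-4-en-1-yl}-4-{[tri(propan-2-yl)silyl]oxy}cyclohex-3-ene-1-carbaldehyde | C=C[C@@](C)(O[Si](CC)(CC)CC)CC[C@H]1C=C(O[Si](C(C)C)(C(C)C)C(C)C)C[C@H](Br)[C@@]1(C)C=O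
F2 | step 8 | (3R,5R)-5-bromo-4,4-dimethyl-3-{(3S)-3-methyl-3-[(triethylsilyl)oxy]pent-4-en-1-yl}-2-[(phenylsulfanyl)methyl]cyclohexan-1-one (both C2 epimers) | C=C[C@@](C)(O[Si](CC)(CC)CC)CC[C@@H]1C(CSc2ccccc2)C(=O)C[C@@H](Br)C1(C)C
F3 | step 8 | (3R,5R)-5-bromo-4,4-dimethyl-3-{(3S)-3-methyl-3-[(triethylsilyl)oxy]pent-4-en-1-yl}-2-[(phenylsulfinyl)methyl]cyclohexan-1-one | C=C[C@@](C)(O[Si](CC)(CC)CC)CC[C@@H]1C(CS(=O)c2ccccc2)C(=O)C[C@@H](Br)C1(C)C
F4 | step 10 | (1S,3R,5R)-5-bromo-4,4-dimethyl-2-methylidene-3-{(3S)-3-methyl-3-[(triethylsilyl)oxy]pent-4-en-1-yl}cyclohexyl methanesulfonate | C=C[C@@](C)(O[Si](CC)(CC)CC)CC[C@@H]1C(=C)[C@@H](OS(C)(=O)=O)C[C@@H](Br)C1(C)C
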